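**Conventions.** Locants follow the target skeleton and are kept for every bicyclic intermediate: C1 is the methyl on C2; C2 CHMe; C3, C4 CH2; C5 C–OH; C6 ring-fusion CH; C7 CH2; C8 CHOH; C9 CMe2; C10 C=O; C11 quaternary carbon; C12, C13 chain CH2; C14–C17 butenolide. β is the face that carries C8–O and C6–H in the target (also C2–H and C11–CH3); α carries C5–OH, C2–CH3 and the C11 chain.

## The problem

Target 36 is a hydroazulene: a cycloheptanone (C2–C3–C4–C5–C6–C10–C11) fused along C5–C6 to a cyclopentane (C5–C9) that carries a gem-dimethyl group at C9 and a secondary alcohol at C8. A two-carbon chain joins the quaternary C11 to a β-substituted butenolide. There are five stereocenters. Only C8 can be bought directly by asymmetric catalysis, so it must relay to the others: C2 and C11 are contiguous, C11 is quaternary, and C5/C6 form a tertiary aldol at a trans ring fusion (C5–OH α, C6–H β). The C10 ketone lies between C11 and C6, so the enolate used to methylate C11 must be regiodefined. The β-hydroxy ketone can dehydrate or undergo retro-aldol cleavage, C6 is epimerisable, and the butenolide tolerates neither hydrides, peroxide nucleophiles nor strong base; both must therefore appear late. The enabling feature is in the seven-membered ring: oxygen on C10 next to C11, an sp3 C6 between C5 and C10, and a C2–C3 ring bond. Cutting C2–C3 and joining C5 to C10 gives a cis-1-alkenyl-2-vinyl siloxycyclopropane (ring C5–C6–C10) on a bicyclo[3.1.0]hexane that already contains the cyclopentane of the target. Its [3,3] shift returns the seven-membered ring as the C10=C11 silyl enol ether with a C4=C5 alkene.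

## Retrosynthesis

**Butenolide (C13–C14).** Target 36 is traced to its C8 silyl ether 35 and then to primary iodide 32 and 4-bromofuran-2(5H)-one 33. Attaching the intact lactone last avoids exposing it to the hydride and base steps. The forward step is an sp3–sp2 Negishi coupling that must tolerate a ketone and a tertiary alcohol. Iodide 32 comes from aldol 30 through alcohol 31.

**C5–O.** Aldol 30 is traced through diol 29 and epoxy alcohol 28 to homoallylic alcohol 27, and so to β,γ-unsaturated ketone 26. The alternative (conjugate the alkene, epoxidise the enone, reduce) would erase C6 and reset it by enolate protonation, which has no clear bias toward the trans fusion. The chosen cut keeps C6 as delivered by the rearrangement and asks two things of the forward chemistry: hydride addition to C10 from the open β face, and delivery of the epoxide oxygen by the resulting α hydroxyl.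

**C11–CH3.** Ketone 26 comes from silyl enol ether 24 by methylation of its lithium enolate 25. The enol ether fixes the enolate at C10=C11; the C2 methyl directs the electrophile to the opposite face.

**Key disconnection (C2–C3 formed, C5–C10 broken).** Enol ether 24 is the rearrangement product of siloxy divinylcyclopropane 23. This removes the seven-membered ring and the C2 stereocenter at once and leaves a bicyclo[3.1.0]hexane. The forward reaction needs the two alkenyl groups cis on the cyclopropane and an (E)-propenyl terminus.

**Masked vinyl group.** The C5 vinyl group of 23 is unveiled from terminal alkyne 22 (Lindlar), which comes from bis-silyl compound 21 and cyclopropanol 20. Carrying C3–C4 as an alkyne means that the carbene adds to a single alkene, the cyclopropylidene carbenoid has no vinyl group to rearrange into, and no cis-divinylcyclopropane exists until the C10 oxygen is silylated. The cost is two steps.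

**C10–C11 and C10–O.** Cyclopropanol 20 comes from gem-dibromide 16 and alkenylboronate 7 by a carbenoid 1,2-metallate shift and oxidation. This makes the C10–C11 bond and places oxygen on C10 in one flask, with inversion at C10 defining which group is exo.

**Cyclopropane and cyclopentane.** Dibromide 16 comes from enyne 14 and bromoform 15; 14 from enol triflate 12 and ethynyltrimethylsilane 13; 12 from silyl ether 10, alcohol 9 and 2,2-dimethylcyclopentane-1,3-dione 8. The dione is achiral, and one catalytic reduction sets C8.

**Alkenyl fragment.** Boronate 7 comes from iodide 5, iodo alcohol 4 and cyclic siloxane 3, which is made from pent-3-yn-1-ol 1. Intermolecular hydrometalation of this alkyne favours the wrong carbon; the silicon tether puts the metal on the carbon next to the chain and cis to the new hydrogen.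

## Roads not taken

**Alternative 1:** The cut removes both methyl groups from the seven-membered ring, from ketone A1 back to 2-allyl enone A2. Forward, Me3Al would add to C2 under Cu(OTf)2 and a chiral phosphoramidite, and the aluminium enolate would be methylated at C11.
- Merits: C2 is set by the catalyst, not by a relay from C8; two stereocenters form in one flask; no low-temperature carbenoid chemistry.
- Weak points: α-substituted cycloalkenones are slow acceptors, and aluminium enolates alkylate poorly without activation. The allyl group has one carbon too many for the C12–C13 chain. A1 has no cyclopentane, so the gem-dimethyl carbon, C8–OH and the trans aldol would still have to be annulated onto a C5/C6/C10 array in which C6 sits between two carbonyls.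
- Comparison: this road is better on absolute control of C2. The chosen plan sets against it that the cyclopentane and C8 are present from the start, that ring formation fixes C2 and C6 together, and that the C11 enolate is regiodefined by construction.

**Alternative 2:** The cut is C7–C8, from bicyclic diketone A3 back to aldehyde enone A4. Forward, [Rh(dppe)]ClO4 would add the C8 aldehyde across the C6=C7 methylene group.
- Merits: a 4-pentenal closing to a cyclopentanone is the best case for hydroacylation; the aldehyde cannot enolise; the step is atom-economical; the C5 oxygen is carried from the start as a silyl ether.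
- Weak points: the alkene is 1,1-disubstituted and conjugated to the C10 ketone; decarbonylation competes; C6 is created in the insertion step with no evident bias toward the trans fusion; C8 must later be reduced selectively beside C9. A4 also presupposes the seven-membered ring with C2, C5 and C11 set.
- Comparison: as a cyclopentane closure it is at least as good as anything here, and it avoids the four-step C5 oxygenation of the chosen plan. The chosen plan answers with a stereospecific origin for C6 and with one step that makes the seven-membered ring and C2.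

**Alternative 3:** The cut is C6–C7, from diketone A5 back to seco diketone A6. Forward, the dilithium bis-enolate would be oxidised with Fe(acac)3.
- Merits: each ketone has a single enolisable position, so the bis-enolate is unambiguous; the disconnection is convergent.
- Weak points: the C6 enolate has the C5 silyloxy group in the β position and can eliminate it; the radical coupling gives no firm control of C6; intramolecular oxidative enolate couplings are substrate-sensitive. Like Alternative 2 it needs the complete seven-membered ring first.
- Comparison: it shares the early C5 oxygen with Alternative 2 and is the shortest closure on paper. The chosen plan avoids an enolate with a β leaving group and fixes C6 by a concerted step.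

Key step: step 14

Assumption: cis-divinylcyclopropane 23 is taken to survive at 0 °C; if it rearranges as it forms, steps 13 and 14 merge without change in the compounds.

## Route

Step 1
Reactants: 1 pent-3-yn-1-ol
Product: 3 (E)-3-ethylidene-2,2-dimethyl-1,2-oxasilolane, via dimethylsilyl ether 2 (not isolated)
Conditions: (HMe2Si)2NH, neat, 60 °C; then Pt2[(CH2=CHSiMe2)2O]3 (0.3 mol%), THF, 20 °C
Reagents that add atoms: 1,1,3,3-tetramethyldisilazane, C[SiH](C)N[SiH](C)C
Why: Silylation gives the hydrosilyl ether, and platinum-catalysed intramolecular hydrosilylation of a homopropargylic silyl ether is 5-exo-dig and syn; silicon therefore ends on the carbon next to the chain and cis to the new vinylic hydrogen, which fixes the geometry of the future C11=C2 alkene.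

Step 2
Reactants: 3 (E)-3-ethylidene-2,2-dimethyl-1,2-oxasilolane
Product: 4 (E)-3-iodopent-3-en-1-ol
Conditions: NIS, (CF3)2CHOH, 0 °C; then aq. NaHCO3
Reagents that add atoms: N-iodosuccinimide, O=C1CCC(=O)N1I
Why: Iododesilylation of an alkenylsiloxane in hexafluoroisopropanol proceeds with retention at the sp2 carbon, and the labile Si–O bond is hydrolysed on work-up; iodine ends trans to the methyl group.

Step 3
Reactants: 4 (E)-3-iodopent-3-en-1-ol
Product: 5 (E)-tert-butyl[(3-iodopent-3-en-1-yl)oxy]dimethylsilane
Conditions: TBSCl, imidazole, CH2Cl2, 0 → 20 °C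
Reagents that add atoms: tert-butyldimethylsilyl chloride, CC(C)(C)[Si](C)(C)Cl
Why: Imidazole-mediated silylation of a primary alcohol.

Step 4
Reactants: 5 (E)-tert-butyl[(3-iodopent-3-en-1-yl)oxy]dimethylsilane
Product: 7 (Z)-alkenylboronate (pinacol boronate on C3 of the pentenyl chain; boron trans to the methyl group), via alkenyllithium 6 (not isolated)
Conditions: t-BuLi (2.1 equiv), Et2O, −78 °C; then iPrOBpin, −78 → 20 °C
Reagents that add atoms: 2-isopropoxy-4,4,5,5-tetramethyl-1,3,2-dioxaborolane, CC(C)OB1OC(C)(C)C(C)(C)O1
Why: Iodine–lithium exchange is fast and stereoretentive at −78 °C, and the alkenyllithium is borylated by the isopropoxy boronate (lithiation–borylation).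

Step 5
Reactants: 8 2,2-dimethylcyclopentane-1,3-dione
Product: 9 (S)-3-hydroxy-2,2-dimethylcyclopentan-1-one
Conditions: (R)-2-methyl-CBS-oxazaborolidine (10 mol%), BH3·SMe2 (0.6 equiv), THF, −20 °C; MeOH
Reagents that add atoms: none
Why: Corey–Bakshi–Shibata reduction; the carbonyl is flanked by a quaternary carbon (large) and a methylene group (small), and the (R)-catalyst should deliver hydride to give the (S)-alcohol, which becomes C8. Substoichiometric borane limits diol formation.

Step 6
Reactants: 9 (S)-3-hydroxy-2,2-dimethylcyclopentan-1-one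
Product: 10 (S)-3-(tert-butyldimethylsilyloxy)-2,2-dimethylcyclopentan-1-one
Conditions: TBSCl, imidazole, DMF, 20 °C
Reagents that add atoms: tert-butyldimethylsilyl chloride, CC(C)(C)[Si](C)(C)Cl
Why: Silylation under weakly basic conditions avoids retro-aldol opening of the β-hydroxy ketone.

Step 7
Reactants: 10 (S)-3-(tert-butyldimethylsilyloxy)-2,2-dimethylcyclopentan-1-one
Product: 12 (S)-4-(tert-butyldimethylsilyloxy)-5,5-dimethylcyclopent-1-en-1-yl trifluoromethanesulfonate, via potassium enolate 11 (not isolated)
Conditions: KHMDS, THF, −78 °C; then PhNTf2, −78 → 0 °C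
Reagents that add atoms: N-phenyl-bis(trifluoromethanesulfonimide), O=S(=O)(N(c1ccccc1)S(=O)(=O)C(F)(F)F)C(F)(F)F
Why: The ketone can enolise only toward C6 because the other α-carbon is quaternary, so a single enolate forms and is O-triflated.

Step 8
Reactants: 12 enol triflate; 13 ethynyltrimethylsilane
Product: 14 (S)-tert-butyldimethyl{[2,2-dimethyl-3-(trimethylsilylethynyl)cyclopent-3-en-1-yl]oxy}silane
Conditions: PdCl2(PPh3)2 (3 mol%), CuI (6 mol%), Et3N, THF, 20 °C
Reagents that add atoms: none
Why: Sonogashira coupling of an enol triflate; the silylalkyne stands in for the C3–C4 vinyl group until the C10 oxygen has been silylated.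

Step 9
Reactants: 14 enyne; 15 bromoform
Product: 16 6,6-dibromo-3-(tert-butyldimethylsilyloxy)-2,2-dimethyl-1-(trimethylsilylethynyl)bicyclo[3.1.0]hexane (3S; cyclopropane trans to the silyloxy group)
Conditions: KOt-Bu, pentane, −20 → 0 °C
Reagents that add atoms: none
Why: Dibromocarbene addition (Doering–Hoffmann conditions) to the only alkene. The inward bromine of the carbene must lie over the five-membered ring, where it would clash with a syn C8 substituent, so addition should occur anti to the silyloxy group; this sets C5 and C6 with C6–H cis to C8–O.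

Step 10
Reactants: 16 dibromide; 7 alkenylboronate
Product: 20 cyclopropanol (C10–OH endo; C10 alkenyl group exo and cis to the C5 alkynyl group), via lithium carbenoid 17 (not isolated), via boron ate complex 18 (not isolated), via cyclopropylboronate 19 (not isolated)
Conditions: n-BuLi (1.05 equiv) added to 16 + 7, THF/Et2O, −100 °C; then → 20 °C; then NaBO3·4H2O, THF/H2O, 0 → 20 °C
Reagents that add atoms: sodium perborate, B(=O)O[O-].[Na+]
Why: Bromine–lithium exchange removes the less hindered exo bromine, and the carbenoid is captured at once by the boronate (Matteson-type in situ protocol). The alkenyl group then migrates from boron to C10 with inversion, displacing the endo bromide, so it ends exo and boron ends endo. Perborate replaces boron by oxygen with retention under mild base that the cyclopropanol tolerates.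

Step 11
Reactants: 20 cyclopropanol
Product: 21 C10 trimethylsilyl ether of 20
Conditions: 1-(trimethylsilyl)imidazole, CH2Cl2, 0 → 20 °C
Reagents that add atoms: 1-(trimethylsilyl)imidazole, C[Si](C)(C)n1ccnc1
Why: A strong, non-acidic silyl donor silylates the hindered tertiary cyclopropanol without the base or Lewis acid that would open the ring.

Step 12
Reactants: 21 bis-silyl compound
Product: 22 terminal alkyne (C5 ethynyl; C10 OSiMe3)
Conditions: AgNO3 (20 mol%), 2,6-lutidine, acetone/H2O, 20 °C
Reagents that add atoms: none
Why: Silver-catalysed protodesilylation cleaves only the C(sp)–Si bond; the silyl ethers are stable under these near-neutral conditions.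

Step 13
Reactants: 22 terminal alkyne
Product: 23 siloxy cis-divinylcyclopropane (C5 vinyl and C10 (E)-alkenyl cis; C10 OSiMe3)
Conditions: H2 (1 atm), Pd/CaCO3 poisoned with Pb(OAc)2, quinoline, hexane/EtOAc, 0 °C
Reagents that add atoms: none
Why: Lindlar semi-hydrogenation stops at the terminal alkene; the trisubstituted alkene and the cyclopropane are inert. The rearrangement substrate is thus made under neutral conditions immediately before use.

Step 14
Reactants: 23 siloxy cis-divinylcyclopropane
Product: 24 hydroazulene dienyl silyl enol ether (C10=C11 enol ether, C4=C5 alkene, C2–H and C6–H both β)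
Conditions: PhMe, trace Et3N, 60 °C
Reagents that add atoms: none
Why: On gentle warming 23 should undergo the [3,3]-sigmatropic cis-divinylcyclopropane to cycloheptadiene rearrangement: both alkenyl groups fold over the three-membered ring in a boat transition state, and C2 bonds to C3 as the strained, donor-substituted C5–C10 bond breaks. The closest known reaction type is the rearrangement of cis-1-alkenyl-2-vinyl siloxycyclopropanes to cycloheptadienyl silyl enol ethers. The seven-membered ring closes by enlargement of the cyclopropane in this concerted six-electron shift, not by an end-to-end cyclisation, so no ring-size competition arises. C2 is the one new stereocenter: the (E)-propenyl terminus keeps its methyl outside the boat, and together with C6 this places C2–H cis to C6–H. C6 is carried through unchanged. The step needs the two alkenyl groups cis on the cyclopropane, which the exo alkenyl group from step 10 provides, and it needs the boat pathway only, which the small C6–H under the boat allows. The enol ether forms regiospecifically at C10=C11 and the second alkene at C4=C5.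

Step 15
Reactants: 24 silyl enol ether
Product: 26 β,γ-unsaturated ketone (C10=O; C11 quaternary with CH3 β; C4=C5 alkene; C6–H β), via lithium enolate 25 (not isolated)
Conditions: MeLi, THF, 0 → 20 °C; then DMPU, MeI, −78 → −30 °C; AcOH, −78 °C
Reagents that add atoms: iodomethane, CI
Why: Methyllithium cleaves the trimethylsilyl enol ether to the regiodefined lithium enolate (Stork enolate generation), which is C-methylated. The C2 methyl is pseudoaxial to avoid allylic strain with the C11 chain, so iodomethane enters from the other face and the new methyl ends trans to the C2 methyl. The cold acidic quench keeps C6 and the C4=C5 alkene in place.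

Step 16
Reactants: 26 β,γ-unsaturated ketone
Product: 27 homoallylic alcohol (C10–OH α)
Conditions: LiAlH4, Et2O, −78 → 0 °C
Reagents that add atoms: none
Why: Hydride should add to the hindered ketone from the β face, which is flanked only by C6–H and the C11 methyl, while the α face is closed by the ring interior and the C11 chain. The resulting α hydroxyl is homoallylic to C4=C5 and points under it.

Step 17
Reactants: 27 homoallylic alcohol
Product: 28 4,5-epoxy alcohol (α-epoxide)
Conditions: VO(acac)2 (5 mol%), t-BuOOH, PhMe, 0 → 20 °C
Reagents that add atoms: tert-butyl hydroperoxide, CC(C)(C)OO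
Why: Vanadium-catalysed hydroxyl-directed epoxidation delivers oxygen to the alkene face of the C10 hydroxyl, trans to C6–H, against the intrinsic preference for the open β face; this sets C5.

Step 18
Reactants: 28 epoxy alcohol
Product: 29 5,10-diol (C5–OH α, tertiary)
Conditions: LiEt3BH, THF, 0 → 40 °C
Reagents that add atoms: none
Why: Triethylborohydride opens the trisubstituted epoxide by SN2 attack at the secondary C4, leaving the tertiary C5–O bond and its configuration untouched.

Step 19
Reactants: 29 diol
Product: 30 β-hydroxy ketone (C5–OH α, C6–H β, C10=O; both silyl ethers in place)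
Conditions: Dess–Martin periodinane, NaHCO3, CH2Cl2, 0 → 20 °C
Reagents that add atoms: none
Why: Dess–Martin oxidation takes the secondary alcohol and leaves the tertiary one; buffered conditions do not enolise C6, which has kept its configuration since step 9.

Step 20
Reactants: 30 β-hydroxy ketone
Product: 31 primary alcohol (C13–OH; C8–OTBS retained)
Conditions: HF·pyridine, pyridine, THF, 0 °C
Reagents that add atoms: none
Why: Buffered HF·pyridine cleaves the primary silyl ether much faster than the secondary one beside the quaternary C9, under conditions mild enough for the tertiary aldol.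

Step 21
Reactants: 31 primary alcohol
Product: 32 primary iodide (C13–I)
Conditions: I2, PPh3, imidazole, CH2Cl2, 0 → 20 °C
Reagents that add atoms: iodine, II
Why: Appel-type iodination is selective for the primary alcohol; the tertiary alcohol does not react.

Step 22
Reactants: 32 primary iodide; 33 4-bromofuran-2(5H)-one
Product: 35 C8 silyl ether of the target, via alkylzinc iodide 34 (not isolated)
Conditions: Zn, LiCl, THF, 40 °C; then 33, Pd(PPh3)4 (5 mol%), THF, 50 °C
Reagents that add atoms: none
Why: Zinc insertion into a primary iodide tolerates the hindered ketone and the hydrogen-bonded tertiary alcohol, and Negishi coupling with the β-bromobutenolide, an activated alkenyl bromide, forms C13–C14.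

Step 23
Reactants: 35 C8 silyl ether
Product: 36 target
Conditions: HF·pyridine, THF, 20 °C
Reagents that add atoms: none
Why: Acidic fluoride removes the last silyl ether without the basic conditions that would provoke retro-aldol cleavage or butenolide isomerisation.

## Compound list

1 | pent-3-yn-1-ol | CC#CCCO | starting material
2 | dimethyl(pent-3-yn-1-yloxy)silane | CC#CCCO[SiH](C)C | intermediate
3 | (E)-3-ethylidene-2,2-dimethyl-1,2-oxasilolane | C/C=C1\CCO[Si]1(C)C | intermediate
4 | (E)-3-iodopent-3-en-1-ol | C/C=C(\CCO)I | intermediate
5 | (E)-tert-butyl[(3-iodopent-3-en-1-yl)oxy]dimethylsilane | C/C=C(\CCO[Si](C)(C)C(C)(C)C)I | intermediate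
6 | (Z)-[1-(tert-butyldimethylsilyloxy)pent-3-en-3-yl]lithium | C/C=C(\CCO[Si](C)(C)C(C)(C)C)[Li] | intermediate
7 | (Z)-tert-butyldimethyl{[3-(4,4,5,5-tetramethyl-1,3,2-dioxaborolan-2-yl)pent-3-en-1-yl]oxy}silane | C/C=C(\CCO[Si](C)(C)C(C)(C)C)B1OC(C)(C)C(C)(C)O1 | intermediate
8 | 2,2-dimethylcyclopentane-1,3-dione | CC1(C)C(=O)CCC1=O | starting material
9 | (S)-3-hydroxy-2,2-dimethylcyclopentan-1-one | O=C1CC[C@H](O)C1(C)C | intermediate
10 | (S)-3-(tert-butyldimethylsilyloxy)-2,2-dimethylcyclopentan-1-one | O=C1CC[C@H](O[Si](C)(C)C(C)(C)C)C1(C)C | intermediate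
11 | potassium (S)-4-(tert-butyldimethylsilyloxy)-5,5-dimethylcyclopent-1-en-1-olate | [K]OC1=CC[C@H](O[Si](C)(C)C(C)(C)C)C1(C)C | intermediate
12 | (S)-4-(tert-butyldimethylsilyloxy)-5,5-dimethylcyclopent-1-en-1-yl trifluoromethanesulfonate | O=S(=O)(OC1=CC[C@H](O[Si](C)(C)C(C)(C)C)C1(C)C)C(F)(F)F | intermediate
13 | ethynyltrimethylsilane | C#C[Si](C)(C)C | starting material
14 | (S)-tert-butyldimethyl{[2,2-dimethyl-3-(trimethylsilylethynyl)cyclopent-3-en-1-yl]oxy}silane | C[Si](C)(C)C#CC1=CC[C@H](O[Si](C)(C)C(C)(C)C)C1(C)C | intermediate
15 | bromoform | BrC(Br)Br | starting material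
16 | 6,6-dibromo-3-(tert-butyldimethylsilyloxy)-2,2-dimethyl-1-(trimethylsilylethynyl)bicyclo[3.1.0]hexane, 3S, cyclopropane trans to the silyloxy group | BrC1(Br)[C@H]2C[C@H](O[Si](C)(C)C(C)(C)C)C(C)(C)[C@@]12C#C[Si](C)(C)C | intermediate
17 | 6-endo-bromo-6-exo-lithio carbenoid from 16 | [Li][C@]1(Br)[C@H]2C[C@H](O[Si](C)(C)C(C)(C)C)C(C)(C)[C@@]12C#C[Si](C)(C)C | intermediate
18 | lithium alkenyl(1-bromocyclopropyl)pinacolborate, boron exo on C10 | [Li+].C/C=C(\CCO[Si](C)(C)C(C)(C)C)[B-]3(OC(C)(C)C(C)(C)O3)[C@]1(Br)[C@H]2C[C@H](O[Si](C)(C)C(C)(C)C)C(C)(C)[C@@]12C#C[Si](C)(C)C | intermediate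
19 | cyclopropylboronate, C10 pinacolboryl endo and (E)-alkenyl exo | C/C=C(\CCO[Si](C)(C)C(C)(C)C)[C@]1(B3OC(C)(C)C(C)(C)O3)[C@H]2C[C@H](O[Si](C)(C)C(C)(C)C)C(C)(C)[C@@]12C#C[Si](C)(C)C | intermediate
20 | cyclopropanol, C10 hydroxyl endo, (E)-alkenyl exo and cis to the C5 silylethynyl group | C/C=C(\CCO[Si](C)(C)C(C)(C)C)[C@]1(O)[C@H]2C[C@H](O[Si](C)(C)C(C)(C)C)C(C)(C)[C@@]12C#C[Si](C)(C)C | intermediate
21 | C10 trimethylsilyl ether of 20 | C/C=C(\CCO[Si](C)(C)C(C)(C)C)[C@]1(O[Si](C)(C)C)[C@H]2C[C@H](O[Si](C)(C)C(C)(C)C)C(C)(C)[C@@]12C#C[Si](C)(C)C | intermediate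
22 | C5 ethynyl siloxycyclopropane | C/C=C(\CCO[Si](C)(C)C(C)(C)C)[C@]1(O[Si](C)(C)C)[C@H]2C[C@H](O[Si](C)(C)C(C)(C)C)C(C)(C)[C@@]12C#C | intermediate
23 | bicyclo[3.1.0]hexane siloxy cis-divinylcyclopropane (C5 vinyl, C10 (E)-alkenyl and OSiMe3) | C/C=C(\CCO[Si](C)(C)C(C)(C)C)[C@]1(O[Si](C)(C)C)[C@H]2C[C@H](O[Si](C)(C)C(C)(C)C)C(C)(C)[C@@]12C=C | intermediate
24 | hydroazulene dienyl silyl enol ether (C10=C11 OSiMe3, C4=C5) | C[C@@H]1CC=C2[C@H](C[C@H](O[Si](C)(C)C(C)(C)C)C2(C)C)C(O[Si](C)(C)C)=C1CCO[Si](C)(C)C(C)(C)C | intermediate
25 | lithium C10=C11 enolate | C[C@@H]1CC=C2[C@H](C[C@H](O[Si](C)(C)C(C)(C)C)C2(C)C)C(O[Li])=C1CCO[Si](C)(C)C(C)(C)C | intermediate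
26 | C11-methylated β,γ-unsaturated ketone (C4=C5, C6–H β, C11–CH3 β) | C[C@@H]1CC=C2[C@H](C[C@H](O[Si](C)(C)C(C)(C)C)C2(C)C)C(=O)[C@]1(C)CCO[Si](C)(C)C(C)(C)C | intermediate
27 | C10 α-alcohol of 26 | C[C@@H]1CC=C2[C@H](C[C@H](O[Si](C)(C)C(C)(C)C)C2(C)C)[C@H](O)[C@]1(C)CCO[Si](C)(C)C(C)(C)C | intermediate
28 | 4,5-α-epoxy C10 alcohol | C[C@@H]1C[C@@H]2O[C@]23[C@H](C[C@H](O[Si](C)(C)C(C)(C)C)C3(C)C)[C@H](O)[C@]1(C)CCO[Si](C)(C)C(C)(C)C | intermediate
29 | 5,10-diol (C5–OH α, C10–OH α) | C[C@@H]1CC[C@]2(O)[C@H](C[C@H](O[Si](C)(C)C(C)(C)C)C2(C)C)[C@H](O)[C@]1(C)CCO[Si](C)(C)C(C)(C)C | intermediate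
30 | trans-fused β-hydroxy ketone, C8 and C13 silyl ethers | C[C@@H]1CC[C@]2(O)[C@H](C[C@H](O[Si](C)(C)C(C)(C)C)C2(C)C)C(=O)[C@]1(C)CCO[Si](C)(C)C(C)(C)C | intermediate
31 | C13 primary alcohol, C8 silyl ether | C[C@@H]1CC[C@]2(O)[C@H](C[C@H](O[Si](C)(C)C(C)(C)C)C2(C)C)C(=O)[C@]1(C)CCO | intermediate
32 | C13 primary iodide, C8 silyl ether | C[C@@H]1CC[C@]2(O)[C@H](C[C@H](O[Si](C)(C)C(C)(C)C)C2(C)C)C(=O)[C@]1(C)CCI | intermediate
33 | 4-bromofuran-2(5H)-one | BrC1=CC(=O)OC1 | starting material
34 | C13 alkylzinc iodide | C[C@@H]1CC[C@]2(O)[C@H](C[C@H](O[Si](C)(C)C(C)(C)C)C2(C)C)C(=O)[C@]1(C)CC[Zn]I | intermediate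
35 | C8 tert-butyldimethylsilyl ether of the target | C[C@@H]1CC[C@]2(O)[C@H](C[C@H](O[Si](C)(C)C(C)(C)C)C2(C)C)C(=O)[C@]1(C)CCC1=CC(=O)OC1 | intermediate
36 | CNP0077405.3 | C[C@@H]1CC[C@]2(O)[C@H](C[C@H](O)C2(C)C)C(=O)[C@]1(C)CCC1=CC(=O)OC1 | target

## Step count and least certain steps

Total: 23 steps. Longest linear sequence: 19 steps (steps 5–23 from dione 8); the boronate branch (steps 1–4) joins at step 10.

**Step 14 (key step).** The α-branched alkenyl group on C10 must turn its terminus over the ring next to the geminal silyloxy group. If this is slow, prolonged heating could open a stepwise diradical pathway and erode C2, or hydrolyse the acid-labile enol ether. Fallback, from 23 to 25: treat 23 with MeLi in THF/DMPU at −78 → 0 °C. This cleaves the cyclopropyl O–Si bond to lithium cyclopropanolate F1, whose alkoxide-accelerated rearrangement gives enolate 25 directly; methylation as in step 15 then gives 26. The charge acceleration replaces thermal activation and skips isolation of 24.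

**Step 10.** The most likely failure is loss of the kinetic exo-lithio configuration through lithium–bromine exchange with unreacted dibromide, or attack of butyllithium on the boronate instead of the dibromide. Migration may also be slow because boron must swing into the crowded endo position. Fallback, from 16 to 18: add n-BuLi to 16 in the presence of the small electrophile iPrOBpin at −100 °C to give α-bromo cyclopropylboronate F8. Then add alkenyllithium 6, made from 5 as in step 4 without the borylation. This forms the same ate complex 18 from the other side, the classical α-halo boronate mode, and continues to 19 and 20.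

**Step 9.** Addition may be sluggish because the alkene is conjugated to the alkyne and sits next to a quaternary carbon, and tert-butoxide can attack the alkynylsilane; any leakage to the β face would also show here. Fallback, from 12 to 23: Stille coupling of 12 with tributyl(vinyl)stannane (Pd(PPh3)4, LiCl) gives the more electron-rich diene F2, and dibromocarbene gives vinyl dibromide F3. The step 10 protocol is then run below −95 °C until capture, to outrun rearrangement of the vinyl carbenoid, and below 0 °C afterwards. It leads through carbenoid F4, ate complex F5 and boronate F6 to divinylcyclopropanol F7, which 1-(trimethylsilyl)imidazole converts at 0 °C into 23. This is two steps shorter but handles a cis-divinylcyclopropane before its oxygen is protected.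

**Step 15.** Proton transfer from the doubly activated C6–H of the product to unreacted enolate would scramble C6, move the alkene into conjugation and leave unmethylated ketone. Fallback, from 24 to 26: Simmons–Smith cyclopropanation of the enol ether (Et2Zn, CH2I2) on the face away from the C2 methyl gives siloxycyclopropane F9. Acid-mediated opening (TsOH, wet CH2Cl2, 0 °C) cleaves the C10–CH2 bond and gives 26 without an enolate (Conia methylation).

**Step 17.** Hydroxyl direction could fail, because step 16 gave the wrong C10 epimer or because the vanadium alkoxide cannot reach the alkene; oxygen would then go to the open β face. Fallback, from 26 to 30: give up C6 and reset it. DBU isomerises 26 to conjugated enone F10; alkaline H2O2 epoxidises it anti to the C8 silyloxy group to give epoxy ketone F11; SmI2 in THF/MeOH at −90 °C opens it to 30. C6 is then set by protonation of the trivalent samarium enolate and, if needed, by equilibration toward the trans-fused epimer, the only one in which the C5 hydroxyl can hydrogen-bond to the C10 carbonyl.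

## Further compounds

F1 | step 14 | lithium cyclopropanolate from 23 | C/C=C(\CCO[Si](C)(C)C(C)(C)C)[C@]1(O[Li])[C@H]2C[C@H](O[Si](C)(C)C(C)(C)C)C(C)(C)[C@@]12C=C
F2 | step 9 | (S)-tert-butyl[(2,2-dimethyl-3-vinylcyclopent-3-en-1-yl)oxy]dimethylsilane | C=CC1=CC[C@H](O[Si](C)(C)C(C)(C)C)C1(C)C
F3 | step 9 | 6,6-dibromo-3-(tert-butyldimethylsilyloxy)-2,2-dimethyl-1-vinylbicyclo[3.1.0]hexane, cyclopropane trans to the silyloxy group | BrC1(Br)[C@H]2C[C@H](O[Si](C)(C)C(C)(C)C)C(C)(C)[C@@]12C=C
F4 | step 9 | 6-endo-bromo-6-exo-lithio carbenoid from F3 | [Li][C@]1(Br)[C@H]2C[C@H](O[Si](C)(C)C(C)(C)C)C(C)(C)[C@@]12C=C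
F5 | step 9 | lithium alkenyl(1-bromocyclopropyl)pinacolborate, vinyl series | [Li+].C/C=C(\CCO[Si](C)(C)C(C)(C)C)[B-]3(OC(C)(C)C(C)(C)O3)[C@]1(Br)[C@H]2C[C@H](O[Si](C)(C)C(C)(C)C)C(C)(C)[C@@]12C=C
F6 | step 9 | cyclopropylboronate, vinyl series | C/C=C(\CCO[Si](C)(C)C(C)(C)C)[C@]1(B3OC(C)(C)C(C)(C)O3)[C@H]2C[C@H](O[Si](C)(C)C(C)(C)C)C(C)(C)[C@@]12C=C
F7 | step 9 | cis-divinylcyclopropanol | C/C=C(\CCO[Si](C)(C)C(C)(C)C)[C@]1(O)[C@H]2C[C@H](O[Si](C)(C)C(C)(C)C)C(C)(C)[C@@]12C=C
F8 | step 10 | 6-endo-bromo-6-exo-pinacolboryl bicyclo[3.1.0]hexane from 16 | CC3(C)OB(OC3(C)C)[C@]1(Br)[C@H]2C[C@H](O[Si](C)(C)C(C)(C)C)C(C)(C)[C@@]12C#C[Si](C)(C)C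
F9 | step 15 | C10–C11 methylene-bridged siloxycyclopropane from 24, methylene β | C[C@@H]1CC=C2[C@H](C[C@H](O[Si](C)(C)C(C)(C)C)C2(C)C)[C@@]3(O[Si](C)(C)C)C[C@@]13CCO[Si](C)(C)C(C)(C)C
F10 | step 17 | conjugated C5=C6 enone | C[C@@H]1CCC2=C(C[C@H](O[Si](C)(C)C(C)(C)C)C2(C)C)C(=O)[C@]1(C)CCO[Si](C)(C)C(C)(C)C
F11 | step 17 | 5,6-α-epoxy ketone | C[C@@H]1CC[C@]2(O3)[C@@]3(C[C@H](O[Si](C)(C)C(C)(C)C)C2(C)C)C(=O)[C@]1(C)CCO[Si](C)(C)C(C)(C)C
A1 | alternative 1 | trans-2,11-dimethyl cycloheptanone ketal with C11 allyl group | C[C@@H]1CCC2(OCCO2)CC(=O)[C@]1(C)CC=C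
A2 | alternative 1 | 8-allyl-1,4-dioxaspiro[4.6]undec-8-en-7-one | C=CCC1=CCCC2(OCCO2)CC1=O
A3 | alternative 2 | bicyclic 1,4-diketone, C5 triethylsilyl ether, C13 tert-butyldiphenylsilyl ether | C[C@@H]1CC[C@]2(O[Si](CC)(CC)CC)[C@H](CC(=O)C2(C)C)C(=O)[C@]1(C)CCO[Si](c1ccccc1)(c1ccccc1)C(C)(C)C
A4 | alternative 2 | C8 aldehyde with C6 exo-methylene cycloheptanone | C[C@@H]1CC[C@@](O[Si](CC)(CC)CC)(C(C)(C)C=O)C(=C)C(=O)[C@]1(C)CCO[Si](c1ccccc1)(c1ccccc1)C(C)(C)C
A5 | alternative 3 | bicyclic 1,4-diketone, C5 triethylsilyl ether, C13 tert-butyldimethylsilyl ether | C[C@@H]1CC[C@]2(O[Si](CC)(CC)CC)[C@H](CC(=O)C2(C)C)C(=O)[C@]1(C)CCO[Si](C)(C)C(C)(C)C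
A6 | alternative 3 | cycloheptanone with C5 side-chain methyl ketone | C[C@@H]1CC[C@@](O[Si](CC)(CC)CC)(C(C)(C)C(C)=O)CC(=O)[C@]1(C)CCO[Si](C)(C)C(C)(C)C
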